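Everything rests on opening the five-membered lactol ring fused to ring B. Its O–CH(OH) carbon is the hydrate carbon of a formyl group that sits ortho to the ring-B carbon bearing the lactone carbonyl, so the two hydrate hydroxyls are enantiotopic. One chiral-palladium carbonylation therefore inserts CO at that ring-B carbon, acylates one of the two hydroxyls, closes the lactol ring and sets the only stereocentre. The precursor is the complete depsidone carrying a phenol, a bromine and a formyl group on three adjacent ring-B carbons; it is assembled by Ullmann etherification of two benzyl-protected arenes, hydrogenolysis, bromination and carbodiimide lactonisation.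

Key step: step 12

Remark: ring A is the methoxy-bearing benzoyl ring and ring B the phenol-bearing ring of the depsidone; the target lactol carbon is (R) as drawn.
Assumption: the ligand antipode that gives the (R)-lactol cannot be predicted and is to be fixed by an analytical screen, and the lactol is taken to be configurationally stable in neutral aprotic media although labile to ring–chain tautomerism under acid or base.

Step 1
Reactants: 1 3,5-dihydroxy-4-methylbenzoic acid
Product: 2 benzyl 3,5-bis(benzyloxy)-4-methylbenzoate
Conditions: BnBr (3.5 equiv), K2CO3, DMF, 60 °C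
Reagents that add atoms: benzyl bromide, BrCc1ccccc1
Why: Williamson O-alkylation of both phenoxides and of the carboxylate should give the tribenzyl compound, whose three benzyl groups can later be removed together.

Step 2
Reactants: 2 benzyl 3,5-bis(benzyloxy)-4-methylbenzoate
Product: 3 [3,5-bis(benzyloxy)-4-methylphenyl]methanol
Conditions: LiAlH4, THF, 0 °C to rt; Fieser work-up
Reagents that add atoms: none
Why: Hydride reduction of the ester by LiAlH4 should give the benzylic alcohol, aryl benzyl ethers being inert to hydride.

Step 3
Reactants: 3 [3,5-bis(benzyloxy)-4-methylphenyl]methanol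
Product: 4 3,5-bis(benzyloxy)-4-methylbenzaldehyde
Conditions: activated MnO2, CH2Cl2, rt
Reagents that add atoms: none
Why: Manganese dioxide oxidation of a benzylic alcohol should stop cleanly at the aldehyde.

Step 4
Reactants: 4 3,5-bis(benzyloxy)-4-methylbenzaldehyde
Product: 5 3,5-bis(benzyloxy)-2-bromo-4-methylbenzaldehyde
Conditions: NBS (1.05 equiv), MeCN, 0 °C to rt, dark
Reagents that add atoms: N-bromosuccinimide, O=C1CCC(=O)N1Br
Why: Electrophilic aromatic bromination can only occur at one of the two equivalent open positions (each ortho and para to a benzyloxy group), and the first bromine together with the formyl group should hold the reaction at monosubstitution.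

Step 5
Reactants: 6 atraric acid (methyl 2,4-dihydroxy-3,6-dimethylbenzoate)
Product: 7 methyl 2-hydroxy-4-methoxy-3,6-dimethylbenzoate
Conditions: MeI (1.05 equiv), K2CO3, acetone, reflux
Reagents that add atoms: iodomethane, CI
Why: Williamson methylation should take only the 4-hydroxyl, because the 2-hydroxyl is chelated to the ester carbonyl and flanked by a methyl group.

Step 6
Reactants: 7 methyl 2-hydroxy-4-methoxy-3,6-dimethylbenzoate
Product: 8 2-hydroxy-4-methoxy-3,6-dimethylbenzoic acid (rhizonic acid)
Conditions: KOH, DMSO–H2O, 80 °C; then cold dilute HCl
Reagents that add atoms: potassium hydroxide, [K+].[OH-]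
Why: Saponification in aqueous DMSO should cleave the hindered salicylate ester, and cold acidification avoids decarboxylation of the electron-rich acid.

Step 7
Reactants: 8 2-hydroxy-4-methoxy-3,6-dimethylbenzoic acid
Product: 9 benzyl 2-hydroxy-4-methoxy-3,6-dimethylbenzoate
Conditions: BnBr (1.05 equiv), KHCO3, DMF, rt
Reagents that add atoms: benzyl bromide, BrCc1ccccc1
Why: SN2 alkylation of the carboxylate under bicarbonate should give the benzyl ester while the chelated phenol stays protonated and free.

Step 8
Reactants: 5 3,5-bis(benzyloxy)-2-bromo-4-methylbenzaldehyde; 9 benzyl 2-hydroxy-4-methoxy-3,6-dimethylbenzoate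
Product: 10 benzyl 2-[2,4-bis(benzyloxy)-6-formyl-3-methylphenoxy]-4-methoxy-3,6-dimethylbenzoate
Conditions: CuI (20 mol %), picolinic acid (40 mol %), K3PO4, DMSO, 100 °C, argon
Reagents that add atoms: none
Why: Ullmann-type copper-catalysed diaryl ether synthesis should join the hindered phenoxide to the aryl bromide, whose ortho formyl group activates the C–Br bond and can chelate copper.

Step 9
Reactants: 10 benzyl 2-[2,4-bis(benzyloxy)-6-formyl-3-methylphenoxy]-4-methoxy-3,6-dimethylbenzoate
Product: 11 2-(6-formyl-2,4-dihydroxy-3-methylphenoxy)-4-methoxy-3,6-dimethylbenzoic acid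
Conditions: H2 (1 atm), 10% Pd/C, EtOAc, rt, stopped after 3 equiv H2
Reagents that add atoms: none
Why: Catalytic hydrogenolysis should cleave the two aryl benzyl ethers and the benzyl ester much faster than it reduces the aryl aldehyde, so stopping at three equivalents of hydrogen should leave the formyl group intact.

Step 10
Reactants: 11 2-(6-formyl-2,4-dihydroxy-3-methylphenoxy)-4-methoxy-3,6-dimethylbenzoic acid
Product: 12 2-(3-bromo-2-formyl-4,6-dihydroxy-5-methylphenoxy)-4-methoxy-3,6-dimethylbenzoic acid
Conditions: NBS (1.0 equiv), MeCN, −20 to 0 °C, dark
Reagents that add atoms: N-bromosuccinimide, O=C1CCC(=O)N1Br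
Why: Electrophilic aromatic bromination should go to the single open ring-B position, which is ortho to one free hydroxyl and para to the other and so far more reactive than the one anisole-type position of ring A.

Step 11
Reactants: 12 2-(3-bromo-2-formyl-4,6-dihydroxy-5-methylphenoxy)-4-methoxy-3,6-dimethylbenzoic acid
Product: 13 7-bromo-8-hydroxy-3-methoxy-1,4,9-trimethyl-11-oxo-11H-dibenzo[b,e][1,4]dioxepine-6-carbaldehyde
Conditions: DCC (1.1 equiv), CH2Cl2–THF (0.01 M), 0 °C to rt
Reagents that add atoms: none
Why: Carbodiimide-mediated lactonisation should close the seven-membered depsidone ring, because only the hydroxyl next to the ether oxygen can reach the activated acid and the other phenol is shielded by bromine and methyl.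

Step 12
Reactants: 13 7-bromo-8-hydroxy-3-methoxy-1,4,9-trimethyl-11-oxo-11H-dibenzo[b,e][1,4]dioxepine-6-carbaldehyde; 14 carbon monoxide
Product: 16 (R)-hypostictic acid (target), via aldehyde hydrate 15 (not isolated)
Conditions: CO (1 atm), H2O (3 equiv), Pd2(dba)3 (2.5 mol %), DTBM-SEGPHOS (6 mol %) in the antipode that gives the (R)-lactol, 2,6-lutidine (1.2 equiv), toluene–1,4-dioxane, 60 °C; Celite filtration, crystallisation from toluene–MeCN, −20 °C
Reagents that add atoms: water, O
Why: Proposed new method: Pd(0) bearing the chiral bisphosphine should insert into the ring-B C–Br bond of 13, CO insertion gives an aroylpalladium bromide, and one hydroxyl of the neighbouring, reversibly formed gem-diol 15 displaces bromide (2,6-lutidine takes up HBr) to give a six-membered acyl(alkoxo)palladacycle from which C(acyl)–O reductive elimination releases the lactone and Pd(0). The closest known reaction types are the racemic palladium-catalysed carbonylative cyclisation of 2-halobenzaldehydes to 3-hydroxy- or 3-alkoxyphthalides and the enantioselective desymmetrising alkoxycarbonylation of prochiral diols. The five-membered lactol ring closes in a 5-exo-trig sense, a hydrate oxygen attacking the acyl carbon held on the adjacent ring carbon. The configuration of the new lactol carbon is controlled only by the chiral ligand on palladium, which selects between the two enantiotopic hydroxyls during palladacycle formation and reductive elimination, the substrate having no other stereocentre. The step needs intramolecular acyl capture to outrun attack of free water on the aroylpalladium (which would give the free acid and then racemic lactol), and this is secured by the ortho placement of formyl and bromine, the small excess of water and the weak hindered base, while the phenol on the other side of the bromine cannot intercept the acyl group because that would require a four-membered ring. Lutidine-buffered aprotic conditions and crystallisation without aqueous base are chosen to suppress ring–chain racemisation of the product.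

Compound list
1 | 3,5-dihydroxy-4-methylbenzoic acid | Cc1c(O)cc(C(=O)O)cc1O | starting material
2 | benzyl 3,5-bis(benzyloxy)-4-methylbenzoate | Cc1c(OCc2ccccc2)cc(C(=O)OCc2ccccc2)cc1OCc1ccccc1 | intermediate
3 | [3,5-bis(benzyloxy)-4-methylphenyl]methanol | Cc1c(OCc2ccccc2)cc(CO)cc1OCc1ccccc1 | intermediate
4 | 3,5-bis(benzyloxy)-4-methylbenzaldehyde | Cc1c(OCc2ccccc2)cc(C=O)cc1OCc1ccccc1 | intermediate
5 | 3,5-bis(benzyloxy)-2-bromo-4-methylbenzaldehyde | Cc1c(OCc2ccccc2)cc(C=O)c(Br)c1OCc1ccccc1 | intermediate
6 | atraric acid (methyl 2,4-dihydroxy-3,6-dimethylbenzoate) | COC(=O)c1c(C)cc(O)c(C)c1O | starting material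
7 | methyl 2-hydroxy-4-methoxy-3,6-dimethylbenzoate | COC(=O)c1c(C)cc(OC)c(C)c1O | intermediate
8 | 2-hydroxy-4-methoxy-3,6-dimethylbenzoic acid (rhizonic acid) | COc1cc(C)c(C(=O)O)c(O)c1C | intermediate
9 | benzyl 2-hydroxy-4-methoxy-3,6-dimethylbenzoate | COc1cc(C)c(C(=O)OCc2ccccc2)c(O)c1C | intermediate
10 | benzyl 2-[2,4-bis(benzyloxy)-6-formyl-3-methylphenoxy]-4-methoxy-3,6-dimethylbenzoate | COc1cc(C)c(C(=O)OCc2ccccc2)c(Oc2c(OCc3ccccc3)c(C)c(OCc3ccccc3)cc2C=O)c1C | intermediate
11 | 2-(6-formyl-2,4-dihydroxy-3-methylphenoxy)-4-methoxy-3,6-dimethylbenzoic acid | COc1cc(C)c(C(=O)O)c(Oc2c(O)c(C)c(O)cc2C=O)c1C | intermediate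
12 | 2-(3-bromo-2-formyl-4,6-dihydroxy-5-methylphenoxy)-4-methoxy-3,6-dimethylbenzoic acid | COc1cc(C)c(C(=O)O)c(Oc2c(O)c(C)c(O)c(Br)c2C=O)c1C | intermediate
13 | 7-bromo-8-hydroxy-3-methoxy-1,4,9-trimethyl-11-oxo-11H-dibenzo[b,e][1,4]dioxepine-6-carbaldehyde (ortho-bromobenzaldehyde depsidone) | COc1cc(C)c2c(c1C)Oc1c(c(C)c(O)c(Br)c1C=O)OC2=O | intermediate
14 | carbon monoxide | [C-]#[O+] | starting material
15 | 7-bromo-6-(dihydroxymethyl)-8-hydroxy-3-methoxy-1,4,9-trimethyl-11H-dibenzo[b,e][1,4]dioxepin-11-one (aldehyde hydrate of 13) | COc1cc(C)c2c(c1C)Oc1c(c(C)c(O)c(Br)c1C(O)O)OC2=O | intermediate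
16 | (R)-hypostictic acid: the depsidone skeleton of 13 with a five-membered lactol–lactone ring fused across C6–C7 of ring B, lactone carbonyl on C7, (R)-configured O–CH(OH) carbon on C6 | COc1cc(C)c2c(c1C)Oc1c(c(C)c(O)c3c1[C@H](O)OC3=O)OC2=O | target

Total step count: 12. Longest linear sequence: 9 steps (steps 1–4, then 8–12).

Steps most likely to fail

Step 12. Selection between the two enantiotopic hydroxyls may be poor, free water may intercept the aroylpalladium intermolecularly, or the lactol may racemise by ring–chain tautomerism at the reaction temperature. The fallback sets out from 13 and uses known chemistry. Achiral palladium-catalysed carbonylative cyclisation of the 2-bromobenzaldehyde (Pd(OAc)2, Xantphos, CO 1 atm, H2O, Et3N, 1,4-dioxane, 80 °C) should give the racemic lactol F1. Preparative chromatography on an immobilised polysaccharide chiral stationary phase (supercritical CO2–MeCN, no acidic or basic additive, sub-ambient temperature) should then separate the enantiomers. The unwanted (S)-lactol F2 is re-equilibrated to F1 with a trace of triethylamine in THF and recycled. The fallback comes back to the route at 16.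

Step 8. The copper-catalysed coupling may stall because both partners are di-ortho-substituted, leaving protodebromination of the aryl bromide as the main event. The fallback sets out from 4 and replaces metal catalysis by nucleophilic aromatic substitution. Electrophilic fluorination with Selectfluor (MeCN, 60 °C) at one of the two equivalent open positions should give 3,5-bis(benzyloxy)-2-fluoro-4-methylbenzaldehyde F3. The caesium phenoxide of 9 (Cs2CO3, DMF, 100 °C) then displaces fluoride, the ortho formyl group stabilising the Meisenheimer adduct. The fallback comes back to the route at 10.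

Step 10. Bromination may lose site selectivity through ipso attack with decarboxylation on the electron-rich ring-A acid, or the hydroquinone-type ring B may be oxidised. The fallback sets out from 11 and reverses the order of ring closure and halogenation. DCC lactonisation (CH2Cl2–THF, high dilution) should first give the bromine-free depsidone aldehyde 8-hydroxy-3-methoxy-1,4,9-trimethyl-11-oxo-11H-dibenzo[b,e][1,4]dioxepine-6-carbaldehyde F4, in which the acid is tied up as the lactone. Amine-mediated ortho-bromination of its single free phenol (NBS, catalytic i-Pr2NH, CH2Cl2, 0 °C) then delivers bromine to the only open ortho position. The fallback comes back to the route at 13.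

Further compounds
F1 | step 12 | racemic lactol (rac-hypostictic acid) | COc1cc(C)c2c(c1C)Oc1c(c(C)c(O)c3c1C(O)OC3=O)OC2=O
F2 | step 12 | (S)-lactol ((S)-hypostictic acid) | COc1cc(C)c2c(c1C)Oc1c(c(C)c(O)c3c1[C@@H](O)OC3=O)OC2=O
F3 | step 8 | 3,5-bis(benzyloxy)-2-fluoro-4-methylbenzaldehyde | Cc1c(OCc2ccccc2)cc(C=O)c(F)c1OCc1ccccc1
F4 | step 10 | 8-hydroxy-3-methoxy-1,4,9-trimethyl-11-oxo-11H-dibenzo[b,e][1,4]dioxepine-6-carbaldehyde | COc1cc(C)c2c(c1C)Oc1c(c(C)c(O)cc1C=O)OC2=O
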